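Retrosynthesis (labdane numbering): the C3 acetate and the C15 acid are unmasked last, C8=C17 is cut to a C8 ketone, ring A is opened at C4–C5, and C9–C11 and C1–C10 are then cut together. This leaves ring B as 3-methylcyclohex-2-enone, a homoprenyl Grignard reagent (C1–C4, C18, C19) and the aldehyde ester C11–C16.
Enabling feature: in ring B the methylene-bearing C8 is a latent carbonyl whose β-carbon is the quaternary C10 (already carrying C20) and whose α-carbon is C9, so one conjugate addition with enolate capture attaches C1 to C10 and C11 to C9.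
Forward order: ring B is bought and both chains are joined to it in step 5. The enolate is captured by an aldehyde because alkylation of this neopentylic enolate with an unactivated iodide is unreliable, and steps 6–7 return C11 to a methylene. Ring A is then closed at C4–C5 by epoxide opening with the extended silyl dienol ether, and C17, the free acid and the acetate follow.
Stereochemistry: C10 comes from the chiral NHC–copper catalyst and C13 from alkaloid-catalysed desymmetrisation of 3-methylglutaric anhydride. C3 comes from Shi epoxidation; its C–O bond is never broken, so the axial acetate needs no inversion. C5 and C9 come from thermodynamic equilibration of the bicyclic enone.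

Key step: step 5

Remark: atoms are numbered as in labdane; because C9 is epimerisable next to the C8 carbonyl, compounds 9–18 are carried as C9 epimer mixtures whose SMILES leave C9 (and C11 in 9 and 10) undefined, and the C10 descriptor switches between S and R along the route only through priority changes.

Step 1
Reactants: 1 3-methylglutaric anhydride
Product: 2 (R)-5-methoxy-3-methyl-5-oxopentanoic acid
Conditions: MeOH (10 equiv), (DHQ)2AQN (10 mol%), Et2O, −40 °C
Reagents that add atoms: methanol, CO
Why: Alkaloid-catalysed desymmetrising methanolysis of a prochiral cyclic anhydride, in which the chiral amine selects one enantiotopic carbonyl and so sets C13, the (R)-acid being secured by the choice between (DHQ)2AQN and its pseudoenantiomer (DHQD)2AQN.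

Step 2
Reactants: 2 (R)-5-methoxy-3-methyl-5-oxopentanoic acid
Product: 3 methyl (R)-5-hydroxy-3-methylpentanoate
Conditions: BH3·SMe2 (1.1 equiv), THF, −10 °C → rt; then H2O
Reagents that add atoms: none
Why: Chemoselective borane reduction of a carboxylic acid in the presence of an ester, which leaves C13 untouched and gives a hydroxy ester that is used crude to forestall lactonisation.

Step 3
Reactants: 3 methyl (R)-5-hydroxy-3-methylpentanoate
Product: 4 methyl (R)-3-methyl-5-oxopentanoate
Conditions: PhI(OAc)2 (1.1 equiv), TEMPO (10 mol%), CH2Cl2, rt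
Reagents that add atoms: none
Why: Nitroxyl-catalysed alcohol oxidation stops at the aldehyde, and C13 is β to both carbonyl groups and cannot epimerise.

Step 4
Reactants: 5 5-bromo-2-methylpent-2-ene
Product: 6 (4-methylpent-3-en-1-yl)magnesium bromide
Conditions: Mg turnings, I2 (crystal), Et2O, gentle reflux
Reagents that add atoms: magnesium, [Mg]
Why: Grignard formation from a primary homoallylic bromide is routine and the reagent is used directly as its ether solution.

Step 5
Reactants: 7 3-methylcyclohex-2-en-1-one; 6 (4-methylpent-3-en-1-yl)magnesium bromide; 4 methyl (R)-3-methyl-5-oxopentanoate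
Product: 9 methyl (3R)-5-hydroxy-3-methyl-5-[(2S)-2-methyl-2-(4-methylpent-3-en-1-yl)-6-oxocyclohexyl]pentanoate (aldol adduct; epimers at C9 and C11), via bromomagnesium enolate 8 (not isolated)
Conditions: Cu(OTf)2 (3 mol%), chiral N-mesityl-N′-(1-hydroxyalk-2-yl)imidazolinium hexafluorophosphate (NHC precursor, 4 mol%), 6 (1.1 equiv), Et2O, 0 °C, slow addition of 7; then 4 (1.3 equiv), −78 °C; aq. NH4Cl
Reagents that add atoms: none
Why: The NHC-bound organocopper species generated from 6 delivers the homoprenyl group to the β-carbon of 7 (C1–C10), and the magnesium enolate 8 so formed, which can only be the C8–C9 enolate, adds to the aldehyde carbon of 4 (C9–C11); no ring is closed. The closest known reaction type is the copper–NHC-catalysed asymmetric conjugate addition of Grignard reagents to 3-substituted cyclohexenones followed by aldol capture of the magnesium enolate. The quaternary centre C10 is controlled by the chiral NHC ligand on copper (the ligand antipode is chosen for the S configuration), and C13 arrives with 4. C9 and the carbinol carbon C11 are formed without control, which does not matter: C11 becomes a methylene in steps 6 and 7 and C9 is equilibrated in step 12. The step needs 1,4- over 1,2-addition, secured by the copper catalyst and slow addition of 7, and fast capture of a hindered neopentylic enolate, secured by offering it an aldehyde instead of an unactivated alkyl halide. Antipodal C10 material ends as a diastereomer because C13 is fixed and can be removed at 19.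

Step 6
Reactants: 9 aldol adduct
Product: 11 methyl (3R)-3-methyl-5-[(2S)-2-methyl-2-(4-methylpent-3-en-1-yl)-6-oxocyclohexylidene]pentanoate (E/Z mixture), via mesylate 10 (not isolated)
Conditions: MsCl, Et3N, CH2Cl2, 0 °C; then DBU, rt
Reagents that add atoms: none
Why: Mesylation followed by base-induced E1cB elimination is the standard dehydration of an aldol to the enone, and the alkene geometry is irrelevant because the C9=C11 bond is reduced in the next step.

Step 7
Reactants: 11 alkylidene ketone
Product: 12 methyl (3R)-3-methyl-5-[(2S)-2-methyl-2-(4-methylpent-3-en-1-yl)-6-oxocyclohexyl]pentanoate (both C9 epimers)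
Conditions: [(Ph3P)CuH]6 (0.4 equiv), H2O (2 equiv), toluene, rt
Reagents that add atoms: none
Why: Copper hydride conjugate reduction is selective for the enone in the presence of the isolated trisubstituted alkene, the ketone and the ester, and protonation of the copper enolate at C9 gives both epimers, which are carried on.

Step 8
Reactants: 12 ketone
Product: 14 methyl (3R)-3-methyl-5-[(2R)-2-methyl-2-(4-methylpent-3-en-1-yl)-6-oxocyclohex-4-en-1-yl]pentanoate (C6=C7 enone), via lithium enolate 13 (not isolated)
Conditions: LiN(i-Pr)2 (1.05 equiv), THF, −78 °C; then PhS(Cl)=N-t-Bu (1.2 equiv), −78 °C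
Reagents that add atoms: none
Why: Kinetic deprotonation takes the unhindered C7 methylene rather than the C9 methine or the less acidic ester α-position, and the sulfinimidoyl chloride converts that enolate into the C6=C7 enone in the same flask (Mukaiyama dehydrogenation).

Step 9
Reactants: 14 enone
Product: 15 methyl (3R)-5-[(2R)-2-{2-[(2S)-3,3-dimethyloxiran-2-yl]ethyl}-2-methyl-6-oxocyclohex-4-en-1-yl]-3-methylpentanoate
Conditions: L-fructose-derived ketone catalyst (enantiomer of the usual D-fructose-derived ketone, 0.3 equiv), Oxone (2KHSO5·KHSO4·K2SO4), K2CO3, Bu4NHSO4, MeCN/CH2(OMe)2/aq. Na2B4O7 buffer, 0 °C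
Reagents that add atoms: potassium peroxymonosulfate (active component of Oxone), [K+].[O-]S(=O)(=O)OO
Why: Shi epoxidation, in which the chiral dioxirane attacks the electron-rich trisubstituted alkene and not the enone, and the L-configured catalyst is expected to set C3 as (S) by reagent control.

Step 10
Reactants: 15 epoxy enone
Product: 17 methyl (3R)-5-[(6R)-6-{2-[(2S)-3,3-dimethyloxiran-2-yl]ethyl}-6-methyl-2-(triethylsilyloxy)cyclohexa-2,4-dien-1-yl]-3-methylpentanoate, via potassium dienolate 16 (not isolated)
Conditions: KN(SiMe3)2 (0.95 equiv), THF, −78 → −20 °C; then Et3SiCl, −78 → 0 °C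
Reagents that add atoms: chlorotriethylsilane, CC[Si](Cl)(CC)CC
Why: Under equilibrating conditions the enone is deprotonated at the γ-carbon C5 to the linear dienolate, the cross-conjugated alternative at the hindered C9 being disfavoured, and O-silylation under basic conditions (silyl dienol ether formation) avoids the silyl triflates that would open the epoxide.

Step 11
Reactants: 17 silyl dienol ether
Product: 18 methyl (3S,5R,10R,13R)-3-hydroxy-8-oxo-17-norlabd-6-en-15-oate (cis-fused; C9 epimers)
Conditions: MeAlCl2 (2 equiv), CH2Cl2, −78 °C; then 1 M HCl, THF, rt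
Reagents that add atoms: none
Why: Epoxide-initiated cation–olefin cyclisation with an enol silyl ether terminator in its vinylogous form, in which the Lewis-acid-activated epoxide is opened at the tertiary carbon C4 by the γ-carbon C5 of the dienol ether to close the six-membered ring A, C3 keeps the configuration from step 9, and attack on the diene face anti to the pseudoaxial C10 methyl through a chair-like ring A with the epoxide oxygen equatorial should set C5 cis to that methyl, which step 12 corrects.

Step 12
Reactants: 18 cis-fused hydroxy enone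
Product: 19 methyl (3S,5S,9S,10R,13R)-3-hydroxy-8-oxo-17-norlabd-6-en-15-oate (trans-fused; C3 hydroxyl axial; side chain equatorial)
Conditions: NaOMe (0.5 equiv), MeOH, 40 °C
Reagents that add atoms: none
Why: Base-mediated equilibration through the extended dienolate (vinylogous epimerisation at C5) and through the enolate at C9 should funnel the mixture to the trans-fused decalin with the side chain equatorial, the arrangement with the fewest 1,3-diaxial interactions, which leaves the C3 hydroxyl axial and anti to the C10 methyl as the target requires.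

Step 13
Reactants: 19 trans-fused hydroxy enone
Product: 20 methyl (3S,5S,9S,10R,13R)-3-hydroxy-8-oxo-17-norlabdan-15-oate
Conditions: H2 (1 atm), Pd/C, EtOAc, rt
Reagents that add atoms: none
Why: Catalytic hydrogenation saturates the conjugated C6=C7 bond without touching ketone, ester or alcohol and creates no stereocentre.

Step 14
Reactants: 20 hydroxy ketone
Product: 21 methyl (3S,5S,9R,10S,13R)-3-hydroxylabd-8(17)-en-15-oate
Conditions: Ph3PCH3Br (4 equiv), KOt-Bu (4 equiv), THF, 0 °C → reflux
Reagents that add atoms: methyltriphenylphosphonium bromide, C[P+](c1ccccc1)(c1ccccc1)c1ccccc1.[Br-]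
Why: Wittig methylenation of the hindered C8 ketone with excess ylide installs C17, and because C9 already has its thermodynamic configuration the basic conditions should not erode it.

Step 15
Reactants: 21 hydroxy ester
Product: 22 (3S,5S,9R,10S,13R)-3-hydroxylabd-8(17)-en-15-oic acid
Conditions: LiOH, THF/MeOH/H2O, 40 °C; then 1 M HCl
Reagents that add atoms: lithium hydroxide, [Li+].[OH-]
Why: Saponification of an unhindered methyl ester that has no stereocentre in its α-position.

Step 16
Reactants: 22 hydroxy acid
Product: 24 (3S,5S,9R,10S,13R)-3-acetoxylabd-8(17)-en-15-oic acid (CNP0281344.1), via mixed anhydride 23 (not isolated)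
Conditions: Ac2O, pyridine, DMAP (cat.), 40 °C; then H2O, THF, rt
Reagents that add atoms: acetic anhydride, CC(=O)OC(C)=O
Why: DMAP-catalysed acylation acetylates the hindered axial C3 hydroxyl with retention, and the mixed carboxylic anhydride formed at C15 is hydrolysed back to the acid in the aqueous stage.

Compound list
1 | 3-methylglutaric anhydride | CC1CC(=O)OC(=O)C1 | starting material
2 | (R)-5-methoxy-3-methyl-5-oxopentanoic acid | OC(=O)C[C@@H](C)CC(=O)OC | intermediate
3 | methyl (R)-5-hydroxy-3-methylpentanoate | OCC[C@@H](C)CC(=O)OC | intermediate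
4 | methyl (R)-3-methyl-5-oxopentanoate | O=CC[C@@H](C)CC(=O)OC | intermediate
5 | 5-bromo-2-methylpent-2-ene | CC(C)=CCCBr | starting material
6 | (4-methylpent-3-en-1-yl)magnesium bromide | CC(C)=CCC[Mg]Br | intermediate
7 | 3-methylcyclohex-2-en-1-one | CC1=CC(=O)CCC1 | starting material
8 | bromomagnesium (S)-3-methyl-3-(4-methylpent-3-en-1-yl)cyclohex-1-en-1-olate | Br[Mg]OC1=C[C@](C)(CCC=C(C)C)CCC1 | intermediate (not isolated)
9 | methyl (3R)-5-hydroxy-3-methyl-5-[(2S)-2-methyl-2-(4-methylpent-3-en-1-yl)-6-oxocyclohexyl]pentanoate (epimers at C9 and C11) | O=C1CCC[C@@](C)(CCC=C(C)C)C1C(O)C[C@@H](C)CC(=O)OC | intermediate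
10 | methanesulfonate of 9 at the C11 hydroxyl | O=C1CCC[C@@](C)(CCC=C(C)C)C1C(OS(C)(=O)=O)C[C@@H](C)CC(=O)OC | intermediate (not isolated)
11 | methyl (3R)-3-methyl-5-[(2S)-2-methyl-2-(4-methylpent-3-en-1-yl)-6-oxocyclohexylidene]pentanoate (E/Z mixture) | O=C1CCC[C@@](C)(CCC=C(C)C)C1=CC[C@@H](C)CC(=O)OC | intermediate
12 | methyl (3R)-3-methyl-5-[(2S)-2-methyl-2-(4-methylpent-3-en-1-yl)-6-oxocyclohexyl]pentanoate (C9 epimers) | O=C1CCC[C@@](C)(CCC=C(C)C)C1CC[C@@H](C)CC(=O)OC | intermediate
13 | lithium C7=C8 enolate of 12 | [Li]OC1=CCC[C@@](C)(CCC=C(C)C)C1CC[C@@H](C)CC(=O)OC | intermediate (not isolated)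
14 | methyl (3R)-3-methyl-5-[(2R)-2-methyl-2-(4-methylpent-3-en-1-yl)-6-oxocyclohex-4-en-1-yl]pentanoate (C9 epimers) | O=C1C=CC[C@@](C)(CCC=C(C)C)C1CC[C@@H](C)CC(=O)OC | intermediate
15 | methyl (3R)-5-[(2R)-2-{2-[(2S)-3,3-dimethyloxiran-2-yl]ethyl}-2-methyl-6-oxocyclohex-4-en-1-yl]-3-methylpentanoate (C9 epimers) | O=C1C=CC[C@@](C)(CC[C@@H]2OC2(C)C)C1CC[C@@H](C)CC(=O)OC | intermediate
16 | potassium linear dienolate of 15 (C8–O, C7=C8, C5=C6) | [K]OC1=CC=C[C@@](C)(CC[C@@H]2OC2(C)C)C1CC[C@@H](C)CC(=O)OC | intermediate (not isolated)
17 | methyl (3R)-5-[(6R)-6-{2-[(2S)-3,3-dimethyloxiran-2-yl]ethyl}-6-methyl-2-(triethylsilyloxy)cyclohexa-2,4-dien-1-yl]-3-methylpentanoate (C9 epimers) | CC[Si](CC)(CC)OC1=CC=C[C@@](C)(CC[C@@H]2OC2(C)C)C1CC[C@@H](C)CC(=O)OC | intermediate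
18 | methyl (3S,5R,10R,13R)-3-hydroxy-8-oxo-17-norlabd-6-en-15-oate (cis-fused, H5 syn to the C10 methyl; C9 epimers) | O=C1C=C[C@H]2C(C)(C)[C@@H](O)CC[C@@]2(C)C1CC[C@@H](C)CC(=O)OC | intermediate
19 | methyl (3S,5S,9S,10R,13R)-3-hydroxy-8-oxo-17-norlabd-6-en-15-oate (trans-fused; 3-OH axial) | O=C1C=C[C@@H]2C(C)(C)[C@@H](O)CC[C@@]2(C)[C@@H]1CC[C@@H](C)CC(=O)OC | intermediate
20 | methyl (3S,5S,9S,10R,13R)-3-hydroxy-8-oxo-17-norlabdan-15-oate | O=C1CC[C@@H]2C(C)(C)[C@@H](O)CC[C@@]2(C)[C@@H]1CC[C@@H](C)CC(=O)OC | intermediate
21 | methyl (3S,5S,9R,10S,13R)-3-hydroxylabd-8(17)-en-15-oate | C=C1CC[C@@H]2C(C)(C)[C@@H](O)CC[C@@]2(C)[C@@H]1CC[C@@H](C)CC(=O)OC | intermediate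
22 | (3S,5S,9R,10S,13R)-3-hydroxylabd-8(17)-en-15-oic acid | C=C1CC[C@@H]2C(C)(C)[C@@H](O)CC[C@@]2(C)[C@@H]1CC[C@@H](C)CC(=O)O | intermediate
23 | acetic (3S,5S,9R,10S,13R)-3-acetoxylabd-8(17)-en-15-oic anhydride | C=C1CC[C@@H]2C(C)(C)[C@@H](OC(C)=O)CC[C@@]2(C)[C@@H]1CC[C@@H](C)CC(=O)OC(C)=O | intermediate (not isolated)
24 | (3S,5S,9R,10S,13R)-3-acetoxylabd-8(17)-en-15-oic acid (CNP0281344.1) | C=C1CC[C@@H]2C(C)(C)[C@@H](OC(C)=O)CC[C@@]2(C)[C@@H]1CC[C@@H](C)CC(=O)O | target

Total step count: 16.
Longest linear sequence: 15 steps (1 → 24 through steps 1–3 and 5–16).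

Steps most likely to fail

1. Step 11. A Lewis-acid-induced hydride shift or proton loss in the activated epoxide may outrun carbon–carbon bond formation. The dienolate of step 10 may also have attacked the epoxide or been silylated from the wrong regioisomer beforehand. The fallback sets out from 15 and rejoins the route at 18, bypassing steps 10 and 11. Anhydrous HCl in Et2O at −40 °C should open the epoxide at its tertiary carbon to the chlorohydrin F1. Et3SiOTf and Et3N in CH2Cl2 then silylate the C3 hydroxyl and, by soft enolisation that is permissible once the epoxide is gone, form the linear dienol ether, giving the bis(triethylsilyl) chloride F2. AgBF4 with 2,6-di-tert-butylpyridine in CH2Cl2 at −78 °C abstracts the tertiary chloride, and the resulting cation alkylates the γ-carbon C5 (tertiary-halide alkylation of a silyl dienol ether). Acidic work-up as in step 11 gives 18.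

2. Step 12. Vinylogous deprotonation at the hindered ring-fusion carbon may be slow, or the equilibrium may leave cis-fused material. The fallback sets out from 18 and rejoins the route at 20, replacing steps 12 and 13. KOt-Bu in t-BuOH followed by a fast quench into cold aqueous AcOH protonates the dienolate at C7 and gives the β,γ-unsaturated ketone F3, in which C5 is trigonal. Hydrogen-atom-transfer hydrogenation (Mn(dpm)3 cat., PhSiH3, t-BuOOH, i-PrOH) then delivers hydrogen to the C5 radical from the axial direction anti to the C10 methyl. A short NaOMe treatment to settle C9 gives 20.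

3. Step 5. Proton transfer from the enolisable aldehyde to the magnesium enolate, or retro-aldol reaction and lactonisation of the magnesium aldolate on warming, may erode the three-component union. The fallback sets out from 7 and rejoins the route at 9. The same copper-catalysed addition of 6 is run and enolate 8 is quenched with Me3SiCl/Et3N to give the trimethylsilyl enol ether F4, which is purified. TiCl4-mediated Mukaiyama aldol addition to 4 in CH2Cl2 at −78 °C, which proceeds through an open transition state without a basic enolate, then gives 9.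

Further compounds
F1 | step 11 | methyl (3R)-5-[(2R)-2-[(3S)-4-chloro-3-hydroxy-4-methylpentyl]-2-methyl-6-oxocyclohex-4-en-1-yl]-3-methylpentanoate (C9 epimers) | O=C1C=CC[C@@](C)(CC[C@H](O)C(C)(C)Cl)C1CC[C@@H](C)CC(=O)OC
F2 | step 11 | methyl (3R)-5-[(6R)-6-[(3S)-4-chloro-4-methyl-3-(triethylsilyloxy)pentyl]-6-methyl-2-(triethylsilyloxy)cyclohexa-2,4-dien-1-yl]-3-methylpentanoate (C9 epimers) | CC[Si](CC)(CC)OC1=CC=C[C@@](C)(CC[C@H](O[Si](CC)(CC)CC)C(C)(C)Cl)C1CC[C@@H](C)CC(=O)OC
F3 | step 12 | methyl (3S,10S,13R)-3-hydroxy-8-oxo-17-norlabd-5-en-15-oate (C9 epimers) | O=C1CC=C2C(C)(C)[C@@H](O)CC[C@@]2(C)C1CC[C@@H](C)CC(=O)OC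
F4 | step 5 | (S)-trimethyl{[3-methyl-3-(4-methylpent-3-en-1-yl)cyclohex-1-en-1-yl]oxy}silane | C[Si](C)(C)OC1=C[C@](C)(CCC=C(C)C)CCC1
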